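(The data are calculated for substances that don't exist; scatter was added.)

At early times the substrate charge barely shows: the blue run has lost 0.0136 M of substrate at 10.0 min and the red run 0.0180 M at 8.00 min, though red carries more. So what stops this reaction?

| setting | blue | red | ochre | flask |
|---|---|---|---|---|
| left-handed substrate | 0.034 M | 0.075 M | 0.050 M | 0.050 M |
| right-handed substrate | 0.034 M | 0.075 M | 0.050 M | 0.050 M |
| partner | 0.055 M | 0.055 M | 0.055 M | 0.0550 M |
| protic impurity | 0.010 M | 0.010 M | 0.0050 M | 0.0100 M |
| free catalyst | 2.5 mM | 2.5 mM | 2.5 mM | 2.5 mM |
| remark | run made earlier | run made earlier | run made earlier |  |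
| time |  |  |  | 1.5 h |

- blue (time / min: left-handed substrate / %, right-handed substrate / %): 10.0: 40, 40; 20.0: 33, 34; 30.0: 32, 31; 40.0: 24, 28; 50.0: 23, 29
- red (time / min: left-handed substrate / %, right-handed substrate / %): 4.00: 48, 45; 8.00: 43, 45; 15.0: 44, 41; 30.0: 39, 41; 50.0: 37, 36
- ochre (time / min: left-handed substrate / %, right-handed substrate / %): 10.0: 39, 45; 20.0: 38, 38; 30.0: 34, 34; 40.0: 31, 35; 50.0: 27, 33

(scatter of a reading: 2 percentage points)

- free catalyst is single-handed; left-handed substrate and right-handed substrate are mirror images of each other, charged as a racemate, each of them at the stated concentration
- what was read earlier has a scatter of 2 percentage points, one standard deviation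
- on the list of suspects stand: free catalyst + right-handed substrate <-> catalyst intermediate B; partner + catalyst intermediate A -> free catalyst + left-handed product; free catalyst + left-handed substrate <-> catalyst intermediate A; left-handed product <-> right-handed product; partner + catalyst intermediate B -> free catalyst + right-handed product; free catalyst -> spent catalyst; partner + protic impurity -> quenched reagent
- an excess is the difference of the two amounts in percent of their sum
- an excess is below zero if the other one leads

Each product takes one partner, and protic impurity, a suspect, takes one too, so I balance partner, the limiting reagent of the flask, with 0.0550 M against 0.100 M of substrates. The partner ceiling, c(partner) minus c(protic impurity) over both substrates charged, is 45.0% for the flask.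

Does the flask get there by 1.5 h? The red run, with the same partner and impurity, reads 0.900 of its usable partner consumed at 50.0 min, so I put the flask a little below its ceiling.

Which hand leads? The ochre run reads a substrate gap of 6 percentage points at 50.0 min, on a scatter of 2 points. But the readings hold substrates, and left-handed product <-> right-handed product stands among the suspects, so I set no figure for the product excess.

1. part of the left-handed substrate and right-handed substrate charged together that has reacted at 1.5 h
2. excess of left-handed product over right-handed product in the product at 1.5 h
3. excess of right-handed substrate over left-handed substrate among what is left of the two at 1.5 h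

The forecast gives 41% reacted, 12% product excess and 8.3% substrate excess, on the ground “Left-handed substrate is consumed slightly faster”; beside its product excess I put no figure of my own.

The flask gives 40.5% reacted, 0.900 of its ceiling, with 0.0187% product excess and 5.78% substrate excess.

    free catalyst + right-handed substrate ⇌ catalyst intermediate B (K = 42.0 L mol⁻¹, k = 9.07 L mol⁻¹ s⁻¹)
    partner + catalyst intermediate A → free catalyst + left-handed product (k = 0.533 L mol⁻¹ s⁻¹)
    free catalyst + left-handed substrate ⇌ catalyst intermediate A (K = 27.0 L mol⁻¹, k = 4.28 L mol⁻¹ s⁻¹)
    left-handed product ⇌ right-handed product (k = 0.00565 s⁻¹)
    partner + catalyst intermediate B → free catalyst + right-handed product (k = 0.260 L mol⁻¹ s⁻¹)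
    free catalyst → spent catalyst (k = 6.41 × 10⁻⁴ s⁻¹)
    partner + protic impurity → quenched reagent (k = 0.298 L mol⁻¹ s⁻¹)

Up to 0.150 h in the flask, partner and protic impurity react together, and the impurity falls to 0.192% of its charge. From then to 1.50 h, partner falls to 9.29% of its charge while the exchange of the two products runs back at 99.6% of its forward turnover, and left-handed product and right-handed product end at 19.9% and 19.9% of the substrates charged. A neighbour flask with 0.22 M of partner has a ceiling of 210%, above the substrates charged, and reaches 98.9% reacted with 51% of its partner left.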